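(Readings and results were generated by integration for substances that don't exist; noise was put on by code.)

In a one-step world with ligand short, the product at the end follows the ligand charged in plain proportion, a power of one.

| flask | starting complex | incoming ligand | leaving ligand | remark | time |
|---|---|---|---|---|---|
| ash | 0.20 M | 0.36 M | 1 M | run made earlier |  |
| birch | 0.20 M | 0.18 M | 1 M | run made earlier |  |
| elm | 0.20 M | 0.27 M | 1 M | run made earlier |  |
| epsilon | 0.20 M | 0.360 M (fed, over 3.0 min) | 1.00 M | all else is in the flask from the start; the feed brings no volume worth counting | 8.0 min |
| beta | 0.20 M | 0.360 M | 1.00 M | everything together at the start | 8.0 min |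
| delta | 0.20 M (fed, over 3.0 min) | 0.360 M | 1.00 M | all else is in the flask from the start; the feed brings no volume worth counting | 8.0 min |

| run | time / min | complex with three exchanged / % |
|---|---|---|
| ash | 0.500 | 0.8 |
| ash | 1.50 | 2.3 |
| ash | 3.00 | 6.3 |
| ash | 4.00 | 6.5 |
| ash | 6.00 | 6.8 |
| ash | 8.00 | 7.5 |
| birch | 0.667 | 0 |
| birch | 2.00 | 1.7 |
| birch | 3.00 | 2.0 |
| birch | 5.00 | 2.3 |
| birch | 8.00 | 2.7 |
| birch | 10.0 | 3.7 |
| elm | 0.667 | 0.4 |
| elm | 2.00 | 3.0 |
| elm | 3.00 | 3.6 |
| elm | 5.00 | 4.8 |
| elm | 8.00 | 4.2 |
| elm | 10.0 | 4.0 |

(each reading ± 0.5 percentage points)

1. the flask that comes out highest in amount of complex with three exchanged, in percent of the starting complex charged, or "all alike" when all lie within 1.5 percentage points (epsilon / beta / delta / all alike)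
2. complex with three exchanged at the end, in percent of the starting complex charged, epsilon
3. complex with three exchanged at the end, in percent of the starting complex charged, beta
4. complex with three exchanged at the end, in percent of the starting complex charged, delta

Two chemists read these runs before the repeat. The first holds a balance view: ash reads 6.5% at 4.00 min and 7.5% at 8.00 min, the feeds end at 3.0 min, and 5.00 min remain, so equal charges should end at equal heights.

The second holds a budget view: flattening marks ligand used up, and the height depends on how much ligand reached complex. She reckons the leverage 1.47, the power with which the late reading of complex with three exchanged follows c(incoming ligand). It is a reading, from ash at 7.5% against birch at 2.7%, each good to 0.5 percentage points, for twice the ligand. It stands above one, so lost ligand costs more than its share: a shift of 14.1% in delivered ligand already spends the margin of 1.5 points. She suspects that ligand has a path needing no complex. In delta it starts at 0.360 M and meets complex as that arrives, while in epsilon it enters onto complex already there. She stakes the order epsilon, beta, delta, and says to watch the leaving ligand released, not the flatness.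

The forecast, on the balance side, gave 6.9% for epsilon, 7.2% for beta, 7.3% for delta and all alike, since “Total charges match ash, so the flasks should converge”.

The simulation gives 9.77% for epsilon, 7.48% for beta and 3.52% for delta, with epsilon higher than either other flask.

    complex with two exchanged + incoming ligand → leaving ligand + complex with three exchanged (k = 0.0260 M⁻¹ s⁻¹)
    starting complex + incoming ligand → leaving ligand + complex with one exchanged (k = 0.0610 M⁻¹ s⁻¹)
    2 incoming ligand → homo dimer (k = 0.0200 M⁻¹ s⁻¹)
    complex with one exchanged + incoming ligand → leaving ligand + complex with two exchanged (k = 0.110 M⁻¹ s⁻¹)
    starting complex ⇌ dormant form (K = 0.840, k = 0.0930 s⁻¹)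
    complex with three exchanged + incoming ligand → leaving ligand + complex with four exchanged (k = 0.0300 M⁻¹ s⁻¹)

Beta released 0.214 M of leaving ligand, epsilon 0.246 M and delta 0.131 M, while homo dimer stands at 0.0721 M, 0.0537 M and 0.113 M in the same order. Beta's value, multiplied by the ratio of released leaving ligand raised to the leverage, gives 9.18% for epsilon and 3.64% for delta. Epsilon and delta have nearly come to rest: incoming ligand, the limiting reagent, stands at 1.9% of its charge in epsilon and 0.90% in delta, and ten times the time brings epsilon to 10.3% and delta to 3.66%. The balance view has its region along late time within one flask. Delta dosed over 0.900 min instead of 3.0 min reads 5.15%, higher than its 3.52% and lower than beta's 7.48%.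

The neighbour of delta with 0.12 M of starting complex released 0.857 leaving ligand per starting complex charged against beta's 1.07, so the leverage gives 5.41% for that neighbour. The simulation gives that neighbour 5.47%.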